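**Retrosynthetic overview**

1. Target 43 ⇐ aryl ester 39 (cage acid 18 + phenol 38). Oxidation of the para-dimethoxy ring A to the quinone is planned to trigger, in one operation, ring expansion to the 2H-pyran and closure of the spiro 1,3-dioxin-4-one (C–O bond from the tertiary cage OH to the quinone carbon that carries the ester oxygen).
2. The 2H-pyran (O1, C2, C3, C4, C4a, C8a of the chromene unit) is carried as a dihydrofuran (O1, C3, C4, C4a, C8a), with C2 held outside the ring as the apex of a cis-fused gem-dimethylcyclopropane (C2, C3, C4). Enabling feature: O1 sits on C8a, which in the quinone is the β-carbon of the enone C8a=C4a–C5=O and the neighbour of C8=O, so the O1–C3 bond can be traded for a C8a=O carbonyl (six-electron ring opening) and O1 returned to C2 by oxa-6π closure.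
3. 38 ⇐ intramolecular carbene cyclopropanation of aryl 2-methylprop-1-enyl ether 32 (from 1,2,3,5-tetramethoxybenzene); the aldehyde carbon becomes C4, the enol ether supplies O1, C3 and C2.
4. 18 ⇐ Claisen rearrangement/intramolecular Diels–Alder cascade of bis(1,1-dimethylallyl) ether 13 (from methyl 2,3,4-trihydroxybenzoate); homochiral menthyloxymethyl ethers allow separation of the two cage diastereomers.
5. Order of ring formation: bicyclo[2.2.2]octene and tetrahydrofuran (step 7) → cyclopropane-fused dihydrofuran (step 15) → 2H-pyran by ring expansion and 1,3-dioxin-4-one (step 19).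

Key step: step 19

Remark on the chemistry: the two cyclopropane-fused carbons of the ring-A fragment form as a racemic cis pair and are both destroyed in step 19, so compounds 35, 36 and 38 to 40 are drawn without descriptors at these two centres (39 and 40 are pairs of diastereomers that converge).

**Route**

Step 1
Reactants: 1 methyl 2,3,4-trihydroxybenzoate; 2 dichlorodiphenylmethane
Product: 3 methyl 4-hydroxy-2,2-diphenyl-1,3-benzodioxole-5-carboxylate
Conditions: Ph2CCl2 (1.2 equiv), neat, 170 °C, argon stream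
Reagents that add atoms: dichlorodiphenylmethane (2), ClC(Cl)(c1ccccc1)c1ccccc1
Why: Catechol ketalisation; the 2-OH is tied up in a hydrogen bond to the ester carbonyl, so the diphenylmethylene bridge should form across O-3/O-4 and leave the salicylate OH free.

Step 2
Reactants: 3; 4 potassium nitrosodisulfonate
Product: 5 methyl 4,7-dioxo-2,2-diphenyl-4,7-dihydro-1,3-benzodioxole-5-carboxylate
Conditions: K2[ON(SO3)2] (2.5 equiv), KH2PO4 buffer, acetone–H2O, 0 °C to rt
Reagents that add atoms: potassium nitrosodisulfonate (4), [K+].[K+].[O]N(S(=O)(=O)[O-])S(=O)(=O)[O-]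
Why: Teuber oxidation of a phenol with a free para position to the para-quinone; the new oxygen enters at the carbon that later becomes the bridgehead C–OH of the cage.

Step 3
Reactants: 5; 6 (1R,2S,5R)-menthyl chloromethyl ether
Product: 8 methyl 4,7-bis{[(1R,2S,5R)-menthyloxy]methoxy}-2,2-diphenyl-1,3-benzodioxole-5-carboxylate, via hydroquinone 7 (not isolated)
Conditions: Na2S2O4, EtOAc–H2O, rt; dried organic phase, then NaH (2.4 equiv), 6 (2.3 equiv), DMF, 0 °C to rt
Reagents that add atoms: (1R,2S,5R)-menthyl chloromethyl ether (6), ClCO[C@@H]1C[C@H](C)CC[C@H]1C(C)C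
Why: Dithionite reduction of the quinone and Williamson alkylation of both phenolates should give two formaldehyde-acetal ethers that behave like MOM groups and carry the homochiral menthyl residues used later to separate the cage diastereomers.

Step 4
Reactants: 8
Product: 9 methyl 3,4-dihydroxy-2,5-bis{[(1R,2S,5R)-menthyloxy]methoxy}benzoate
Conditions: H2 (1 atm), 10% Pd/C, EtOAc–MeOH, rt
Reagents that add atoms: none
Why: Hydrogenolysis of the doubly benzylic diphenylmethylene ketal should free the catechol, while the non-benzylic acetal ethers and the ester are not touched.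

Step 5
Reactants: 10 2-methylbut-3-en-2-ol; 11 di-tert-butyl dicarbonate
Product: 12 tert-butyl 2-methylbut-3-en-2-yl carbonate
Conditions: n-BuLi, THF, −78 °C; then Boc2O, −78 °C to rt
Reagents that add atoms: di-tert-butyl dicarbonate (11), CC(C)(C)OC(=O)OC(=O)OC(C)(C)C
Why: Acylation of the lithium alkoxide of a tertiary allylic alcohol with Boc2O is a standard entry to this tertiary allylic carbonate.

Step 6
Reactants: 9; 12
Product: 13 methyl 2,5-bis{[(1R,2S,5R)-menthyloxy]methoxy}-3,4-bis[(2-methylbut-3-en-2-yl)oxy]benzoate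
Conditions: Pd(PPh3)4 (5 mol %), 12 (2.5 equiv), THF, 0 °C to rt
Reagents that add atoms: tert-butyl 2-methylbut-3-en-2-yl carbonate (12), CC(C)(C)OC(=O)OC(C)(C)C=C
Why: Decarboxylative Tsuji–Trost O-allylation, in which the phenolate attacks the more substituted terminus of the 1,1-dimethylallyl–palladium complex and so gives the branched aryl ethers needed for the Claisen step.

Step 7
Reactants: 13
Product: 15 methyl 5,5-dimethyl-3-(3-methylbut-2-en-1-yl)-1,7-bis{[(1R,2S,5R)-menthyloxy]methoxy}-2-oxo-4-oxatricyclo[4.3.1.0(3,7)]dec-8-ene-8-carboxylate (cage configuration as in 43), via cyclohexa-2,4-dienone 14 (not isolated)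
Conditions: degassed DMF, 120 °C; chromatographic separation from the diastereomer that has the mirror-image cage
Reagents that add atoms: none
Why: Aromatic Claisen rearrangement/intramolecular Diels–Alder cascade of the kind used for caged xanthone cores: the allyl ether para to the ester shifts to the neighbouring oxygen-bearing carbon (prenyl group, quaternary centre), the remaining 1,1-dimethylallyl ether then adds across the 1,3-diene of the dienone, closing the bicyclo[2.2.2]octene and the tetrahydrofuran and fixing the other three centres relative to the first through the tether geometry; the absolute sense is not induced but selected by separating the two menthyl-tagged diastereomers.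

Step 8
Reactants: 15; 16 lithium hydroxide
Product: 18 1,7-dihydroxy-5,5-dimethyl-3-(3-methylbut-2-en-1-yl)-2-oxo-4-oxatricyclo[4.3.1.0(3,7)]dec-8-ene-8-carboxylic acid (configuration as in 43), via lithium carboxylate 17 (not isolated)
Conditions: LiOH·H2O, THF–MeOH–H2O, rt; then CF3CO2H–CH2Cl2–H2O, 0 °C
Reagents that add atoms: lithium hydroxide (16), [Li+].[OH-]
Why: Saponification of the methyl enoate while both tertiary alcohols are still masked (no retro-aldol path), then acid hydrolysis of the two formaldehyde acetals, which should release menthol and formaldehyde and leave the C–O bonds of the cage intact.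

Step 9
Reactants: 19 1,2,3,5-tetramethoxybenzene; 20 N,N-dimethylformamide; 21 water
Product: 23 2,3,4,6-tetramethoxybenzaldehyde, via iminium chloride 22 (not isolated)
Conditions: POCl3, DMF, 0 to 60 °C; then aqueous NaOAc
Reagents that add atoms: N,N-dimethylformamide (20), CN(C)C=O; water (21), O
Why: Vilsmeier–Haack formylation of an electron-rich arene; the two free positions are equivalent, so a single aldehyde should form.

Step 10
Reactants: 23
Product: 25 2-hydroxy-3,4,6-trimethoxybenzaldehyde, via aryloxydichloroborane 24 (not isolated)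
Conditions: BCl3 (1.1 equiv), CH2Cl2, −78 to 0 °C; aqueous work-up
Reagents that add atoms: none
Why: Chelation-controlled ether cleavage ortho to the carbonyl by BCl3; of the two ortho methoxy groups, the one buttressed by the neighbouring 3-methoxy group is twisted out of plane and should be cleaved first.

Step 11
Reactants: 25; 26 1-bromo-2-methylprop-1-ene
Product: 27 3,4,6-trimethoxy-2-[(2-methylprop-1-en-1-yl)oxy]benzaldehyde
Conditions: copper iodide CuI (10 mol %), N,N-dimethylglycine hydrochloride (30 mol %), Cs2CO3, 1,4-dioxane, 90 °C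
Reagents that add atoms: 1-bromo-2-methylprop-1-ene (26), CC(C)=CBr
Why: Ullmann-type copper-catalysed C–O coupling of a phenol with a vinyl bromide should give the aryl enol ether directly, with the ring oxygen already on the carbon that becomes C8a of the chromene.

Step 12
Reactants: 27
Product: 28 4-hydroxy-3,6-dimethoxy-2-[(2-methylprop-1-en-1-yl)oxy]benzaldehyde
Conditions: NaSEt (3 equiv), DMF, 100 °C; aqueous NH4Cl
Reagents that add atoms: none
Why: Nucleophilic demethylation (SN2 at methyl) by thiolate should prefer the methoxy group whose phenolate is best stabilised, here the one para to the formyl group and flanked by a second methoxy group.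

Step 13
Reactants: 28; 29 tert-butyldimethylsilyl chloride
Product: 30 4-[(tert-butyldimethylsilyl)oxy]-3,6-dimethoxy-2-[(2-methylprop-1-en-1-yl)oxy]benzaldehyde
Conditions: TBSCl, imidazole, DMF, rt
Reagents that add atoms: tert-butyldimethylsilyl chloride (29), CC(C)(C)[Si](C)(C)Cl
Why: Standard silylation of the only free phenol, so that no acidic O–H is present when the diazo compound is generated.

Step 14
Reactants: 30; 31 4-methylbenzenesulfonohydrazide
Product: 32 (E)-N'-({4-[(tert-butyldimethylsilyl)oxy]-3,6-dimethoxy-2-[(2-methylprop-1-en-1-yl)oxy]phenyl}methylidene)-4-methylbenzenesulfonohydrazide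
Conditions: TsNHNH2, MeOH, rt
Reagents that add atoms: 4-methylbenzenesulfonohydrazide (31), Cc1ccc(cc1)S(=O)(=O)NN
Why: Condensation of an aryl aldehyde with tosylhydrazide gives the Bamford–Stevens carbene precursor.

Step 15
Reactants: 32
Product: 35 tert-butyl[(3,6-dimethoxy-1,1-dimethyl-1a,6b-dihydro-1H-cyclopropa[b][1]benzofuran-4-yl)oxy]dimethylsilane (cis-fused, racemic), via sodium salt 33 (not isolated), via aryldiazomethane 34 (not isolated)
Conditions: NaH, THF, 0 °C; then Rh2(OAc)4 (1 mol %), BnEt3NCl (10 mol %), 1,4-dioxane, 40 °C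
Reagents that add atoms: none
Why: Bamford–Stevens generation of the aryldiazomethane and rhodium-carbene cyclopropanation of the electron-rich enol ether held in the ortho position; the one-atom oxygen tether allows only the cis-fused 2-oxabicyclo[3.1.0]hexane, so dihydrofuran and gem-dimethylcyclopropane form together as a racemic pair whose two centres disappear in step 19.

Step 16
Reactants: 35
Product: 36 3,6-dimethoxy-1,1-dimethyl-1a,6b-dihydro-1H-cyclopropa[b][1]benzofuran-4-ol
Conditions: Bu4NF (1.1 equiv), AcOH (1.1 equiv), THF, 0 °C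
Reagents that add atoms: none
Why: Fluoride cleavage of the aryl silyl ether under buffered conditions that should leave the cyclopropyl aryl ether alone.

Step 17
Reactants: 36; 37 1-bromo-3-methylbut-2-ene
Product: 38 3,6-dimethoxy-1,1-dimethyl-5-(3-methylbut-2-en-1-yl)-1a,6b-dihydro-1H-cyclopropa[b][1]benzofuran-4-ol
Conditions: NaH, toluene, 0 °C to rt
Reagents that add atoms: 1-bromo-3-methylbut-2-ene (37), CC(C)=CCBr
Why: ortho-C-Alkylation of a sodium phenolate in a non-polar solvent; the only open ortho position lies between the phenol and the 6-methoxy group, the other ortho carbon and the para carbon being substituted.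

Step 18
Reactants: 18; 38
Product: 39 3,6-dimethoxy-1,1-dimethyl-5-(3-methylbut-2-en-1-yl)-1a,6b-dihydro-1H-cyclopropa[b][1]benzofuran-4-yl ester of acid 18
Conditions: EDC·HCl, DMAP, CH2Cl2, 0 °C to rt
Reagents that add atoms: none
Why: Steglich esterification of the enoic acid with the phenol; the two tertiary alcohols of 18 are too hindered to compete.

Step 19
Reactants: 39; 21 water
Product: 43 target CNP0222516.1, via acyloxyquinone 40 (not isolated), via alkylidene trione 41 (not isolated), via pyranoquinone 42 (not isolated)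
Conditions: (NH4)2Ce(NO3)6 (2.5 equiv), MeCN–H2O (4:1), 0 °C; extraction into toluene, then 60 °C
Reagents that add atoms: water (21), O
Why: Proposed new method: (NH4)2Ce(NO3)6 should oxidise the para-dimethoxyarene to the 2-acyloxy-1,4-benzoquinone 40 (both quinone oxygens from water), which makes the dihydrofuran oxygen a vinylogous-ester oxygen on a non-aromatic ring, so that the fused 2-oxabicyclo[3.1.0]hex-3-ene can open by a thermal six-electron cycloreversion (O–CH and CH–CMe2 σ bonds together with the ring C=C) to the 2-(3-methylbut-2-enylidene)-1,3-dione unit of 41 and reclose by disrotatory oxa-6π electrocyclisation of the new C=O onto the CMe2 terminus, which enlarges the five-membered O-ring by the former cyclopropane carbon to the 2,2-dimethyl-2H-pyran of 42. The closest known reaction types are the thermal unravelling of furan–carbene adducts (2-oxabicyclo[3.1.0]hex-3-enes) to cis-dienones and 2H-pyrans and the oxa-6π closure of 2-alkylidene-1,3-diones in classical chromene syntheses; what is new is that the opening is switched on by the arene-to-quinone oxidation, the aromatic precursor having no low-energy path to the ring-opened form. The 1,3-dioxin-4-one ring should then close by 6-exo-trig oxa-Michael addition of the tertiary cage OH to the acyloxy-bearing quinone carbon, followed by C-protonation of the enol between the spiro carbon and the ketone. The spiro carbon and the adjacent CH(prenyl) carbon are controlled by the four cage centres: the addition is reversible and the CH centre is epimerisable, so the arrangement of 43 should accumulate as the most stable diastereomer. The step needs oxa-6π closure onto the carbonyl that neighbours the second ring carbonyl (5,8-dione and not the isomeric ortho-quinone), which the reversibility of this closure and the stability of the cross-conjugated ene-1,4-dione should secure, and it needs the oxidant to spare the cyclopropane and the prenyl groups, which the much lower oxidation potential of the para-dimethoxyarene and the low temperature should secure.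

**Compound list**

1 | methyl 2,3,4-trihydroxybenzoate | COC(=O)c1ccc(O)c(O)c1O | starting material
2 | dichlorodiphenylmethane | ClC(Cl)(c1ccccc1)c1ccccc1 | starting material
3 | methyl 4-hydroxy-2,2-diphenyl-1,3-benzodioxole-5-carboxylate | COC(=O)c1ccc2OC(c3ccccc3)(c3ccccc3)Oc2c1O | intermediate
4 | potassium nitrosodisulfonate | [K+].[K+].[O]N(S(=O)(=O)[O-])S(=O)(=O)[O-] | starting material
5 | methyl 4,7-dioxo-2,2-diphenyl-4,7-dihydro-1,3-benzodioxole-5-carboxylate | COC(=O)C1=CC(=O)C2=C(OC(c3ccccc3)(c3ccccc3)O2)C1=O | intermediate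
6 | (1R,2S,5R)-menthyl chloromethyl ether | ClCO[C@@H]1C[C@H](C)CC[C@H]1C(C)C | starting material
7 | methyl 4,7-dihydroxy-2,2-diphenyl-1,3-benzodioxole-5-carboxylate | COC(=O)c1cc(O)c2OC(c3ccccc3)(c3ccccc3)Oc2c1O | intermediate
8 | methyl 4,7-bis{[(1R,2S,5R)-menthyloxy]methoxy}-2,2-diphenyl-1,3-benzodioxole-5-carboxylate | COC(=O)c1cc(OCO[C@@H]4C[C@H](C)CC[C@H]4C(C)C)c2OC(c3ccccc3)(c3ccccc3)Oc2c1OCO[C@@H]1C[C@H](C)CC[C@H]1C(C)C | intermediate
9 | methyl 3,4-dihydroxy-2,5-bis{[(1R,2S,5R)-menthyloxy]methoxy}benzoate | COC(=O)c1cc(OCO[C@@H]2C[C@H](C)CC[C@H]2C(C)C)c(O)c(O)c1OCO[C@@H]1C[C@H](C)CC[C@H]1C(C)C | intermediate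
10 | 2-methylbut-3-en-2-ol | CC(C)(O)C=C | starting material
11 | di-tert-butyl dicarbonate | CC(C)(C)OC(=O)OC(=O)OC(C)(C)C | starting material
12 | tert-butyl 2-methylbut-3-en-2-yl carbonate | CC(C)(C)OC(=O)OC(C)(C)C=C | intermediate
13 | methyl 2,5-bis{[(1R,2S,5R)-menthyloxy]methoxy}-3,4-bis[(2-methylbut-3-en-2-yl)oxy]benzoate | COC(=O)c1cc(OCO[C@@H]2C[C@H](C)CC[C@H]2C(C)C)c(OC(C)(C)C=C)c(OC(C)(C)C=C)c1OCO[C@@H]1C[C@H](C)CC[C@H]1C(C)C | intermediate
14 | methyl 2,5-bis{[(1R,2S,5R)-menthyloxy]methoxy}-3-[(2-methylbut-3-en-2-yl)oxy]-3-(3-methylbut-2-en-1-yl)-4-oxocyclohexa-1,5-diene-1-carboxylate (C-3 as drawn) | C=CC(C)(C)O[C@@]1(CC=C(C)C)C(=O)C(OCO[C@@H]2C[C@H](C)CC[C@H]2C(C)C)=CC(C(=O)OC)=C1OCO[C@@H]1C[C@H](C)CC[C@H]1C(C)C | intermediate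
15 | methyl 5,5-dimethyl-3-(3-methylbut-2-en-1-yl)-1,7-bis{[(1R,2S,5R)-menthyloxy]methoxy}-2-oxo-4-oxatricyclo[4.3.1.0(3,7)]dec-8-ene-8-carboxylate (cage as in 43) | COC(=O)C1=C[C@]2(OCO[C@@H]4C[C@H](C)CC[C@H]4C(C)C)C[C@H]3C(C)(C)O[C@@](CC=C(C)C)(C2=O)[C@@]13OCO[C@@H]1C[C@H](C)CC[C@H]1C(C)C | intermediate
16 | lithium hydroxide | [Li+].[OH-] | starting material
17 | lithium salt of the bis(menthyloxymethyl)-protected cage acid | [Li+].[O-]C(=O)C1=C[C@]2(OCO[C@@H]4C[C@H](C)CC[C@H]4C(C)C)C[C@H]3C(C)(C)O[C@@](CC=C(C)C)(C2=O)[C@@]13OCO[C@@H]1C[C@H](C)CC[C@H]1C(C)C | intermediate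
18 | 1,7-dihydroxy-5,5-dimethyl-3-(3-methylbut-2-en-1-yl)-2-oxo-4-oxatricyclo[4.3.1.0(3,7)]dec-8-ene-8-carboxylic acid (cage as in 43) | OC(=O)C1=C[C@]2(O)C[C@H]3C(C)(C)O[C@@](CC=C(C)C)(C2=O)[C@@]13O | intermediate
19 | 1,2,3,5-tetramethoxybenzene | COc1cc(OC)c(OC)c(OC)c1 | starting material
20 | N,N-dimethylformamide | CN(C)C=O | starting material
21 | water | O | starting material
22 | N,N-dimethyl-1-(2,3,4,6-tetramethoxyphenyl)methaniminium chloride | COc1cc(OC)c(OC)c(OC)c1C=[N+](C)C.[Cl-] | intermediate
23 | 2,3,4,6-tetramethoxybenzaldehyde | COc1cc(OC)c(OC)c(OC)c1C=O | intermediate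
24 | dichloro(2-formyl-3,5,6-trimethoxyphenoxy)borane | COc1cc(OC)c(OC)c(OB(Cl)Cl)c1C=O | intermediate
25 | 2-hydroxy-3,4,6-trimethoxybenzaldehyde | COc1cc(OC)c(OC)c(O)c1C=O | intermediate
26 | 1-bromo-2-methylprop-1-ene | CC(C)=CBr | starting material
27 | 3,4,6-trimethoxy-2-[(2-methylprop-1-en-1-yl)oxy]benzaldehyde | COc1cc(OC)c(OC)c(OC=C(C)C)c1C=O | intermediate
28 | 4-hydroxy-3,6-dimethoxy-2-[(2-methylprop-1-en-1-yl)oxy]benzaldehyde | COc1cc(O)c(OC)c(OC=C(C)C)c1C=O | intermediate
29 | tert-butyldimethylsilyl chloride | CC(C)(C)[Si](C)(C)Cl | starting material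
30 | 4-[(tert-butyldimethylsilyl)oxy]-3,6-dimethoxy-2-[(2-methylprop-1-en-1-yl)oxy]benzaldehyde | COc1cc(O[Si](C)(C)C(C)(C)C)c(OC)c(OC=C(C)C)c1C=O | intermediate
31 | 4-methylbenzenesulfonohydrazide | Cc1ccc(cc1)S(=O)(=O)NN | starting material
32 | (E)-tosylhydrazone of 30 | COc1cc(O[Si](C)(C)C(C)(C)C)c(OC)c(OC=C(C)C)c1/C=N/NS(=O)(=O)c1ccc(C)cc1 | intermediate
33 | sodium salt of tosylhydrazone 32 | [Na+].COc1cc(O[Si](C)(C)C(C)(C)C)c(OC)c(OC=C(C)C)c1/C=N/[N-]S(=O)(=O)c1ccc(C)cc1 | intermediate
34 | tert-butyl{4-(diazomethyl)-2,5-dimethoxy-3-[(2-methylprop-1-en-1-yl)oxy]phenoxy}dimethylsilane | COc1cc(O[Si](C)(C)C(C)(C)C)c(OC)c(OC=C(C)C)c1C=[N+]=[N-] | intermediate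
35 | tert-butyl[(3,6-dimethoxy-1,1-dimethyl-1a,6b-dihydro-1H-cyclopropa[b][1]benzofuran-4-yl)oxy]dimethylsilane (cis-fused, racemic) | COc1cc(O[Si](C)(C)C(C)(C)C)c(OC)c2OC3C(c12)C3(C)C | intermediate
36 | 3,6-dimethoxy-1,1-dimethyl-1a,6b-dihydro-1H-cyclopropa[b][1]benzofuran-4-ol (cis-fused, racemic) | COc1cc(O)c(OC)c2OC3C(c12)C3(C)C | intermediate
37 | 1-bromo-3-methylbut-2-ene | CC(C)=CCBr | starting material
38 | 3,6-dimethoxy-1,1-dimethyl-5-(3-methylbut-2-en-1-yl)-1a,6b-dihydro-1H-cyclopropa[b][1]benzofuran-4-ol (cis-fused, racemic) | COc1c(CC=C(C)C)c(O)c(OC)c2OC3C(c12)C3(C)C | intermediate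
39 | ester of acid 18 with phenol 38 (cage as in 43; both cis configurations of the cyclopropane-fused pair) | COc1c(CC=C(C)C)c(OC(=O)C4=C[C@]5(O)C[C@H]6C(C)(C)O[C@@](CC=C(C)C)(C5=O)[C@@]46O)c(OC)c2OC3C(c12)C3(C)C | intermediate
40 | 1,1-dimethyl-5-(3-methylbut-2-en-1-yl)-3,6-dioxo-1a,3,6,6b-tetrahydro-1H-cyclopropa[b][1]benzofuran-4-yl ester of acid 18 | O=C1C(CC=C(C)C)=C(OC(=O)C4=C[C@]5(O)C[C@H]6C(C)(C)O[C@@](CC=C(C)C)(C5=O)[C@@]46O)C(=O)C2=C1C3C(O2)C3(C)C | intermediate
41 | 4-(3-methylbut-2-en-1-ylidene)-2-(3-methylbut-2-en-1-yl)-3,5,6-trioxocyclohex-1-en-1-yl ester of acid 18 | O=C1C(CC=C(C)C)=C(OC(=O)C4=C[C@]5(O)C[C@H]6C(C)(C)O[C@@](CC=C(C)C)(C5=O)[C@@]46O)C(=O)C(=O)C1=CC=C(C)C | intermediate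
42 | 2,2-dimethyl-6-(3-methylbut-2-en-1-yl)-5,8-dioxo-5,8-dihydro-2H-chromen-7-yl ester of acid 18 | O=C1C(CC=C(C)C)=C(OC(=O)C4=C[C@]5(O)C[C@H]6C(C)(C)O[C@@](CC=C(C)C)(C5=O)[C@@]46O)C(=O)C2=C1C=CC(C)(C)O2 | intermediate
43 | target CNP0222516.1 (spiro 1,3-dioxin-4-one linking the caged core to the 2,2-dimethyl-6-prenyl-6,7-dihydro-2H-chromene-5,8-dione) | CC(C)=CC[C@H]1C(=O)C2=C(OC(C)(C)C=C2)C(=O)[C@@]12OC(=O)C1=C[C@]3(O)C[C@H]4C(C)(C)O[C@@](CC=C(C)C)(C3=O)[C@@]14O2 | target

**Summary and fallbacks**

Total step count: 19. Longest linear sequence: 11 steps (steps 9 to 19).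

Step 19 (Proposed new method). After oxidation, the six-electron opening of the cyclopropane-fused dihydrofuran may be slower than decay of the acyloxyquinone, or one-electron oxidation may cleave the cyclopropane. The oxa-6π closure may also take place on the other carbonyl, and equilibration at the spiro centre may stay incomplete. The fallback uses known chemistry, sets out from 30 and returns at 42. Mild acid hydrolysis of the enol ether (pyridinium p-toluenesulfonate, aqueous acetone) should give 4-[(tert-butyldimethylsilyl)oxy]-2-hydroxy-3,6-dimethoxybenzaldehyde F1. Addition of 2-methylprop-1-enylmagnesium bromide (2.2 equiv) should give the allylic alcohol 5-[(tert-butyldimethylsilyl)oxy]-2-(1-hydroxy-3-methylbut-2-en-1-yl)-3,6-dimethoxyphenol F2. Acid-catalysed cyclodehydration (pyridinium p-toluenesulfonate, toluene, 80 °C; ortho-quinone methide then oxa-6π) should give tert-butyl[(5,8-dimethoxy-2,2-dimethyl-2H-chromen-7-yl)oxy]dimethylsilane F3. Bu4NF/AcOH should free 5,8-dimethoxy-2,2-dimethyl-2H-chromen-7-ol F4, and NaH/prenyl bromide in toluene should give 5,8-dimethoxy-2,2-dimethyl-6-(3-methylbut-2-en-1-yl)-2H-chromen-7-ol F5. Steglich coupling with 18 should give the chromenyl ester F6, and oxidation with (NH4)2Ce(NO3)6 in MeCN–H2O at 0 °C should give pyranoquinone 42, which closes to 43 as in step 19.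

Step 7. The first Claisen shift may take the other allyl ether and lead to the isomeric cage, and the two cage diastereomers may not separate because the menthyl auxiliaries are remote. The fallback sets out from 13 and returns at 18. The unseparated mixture of 15 and the diastereomer with the mirror-image cage F7 is taken through the conditions of step 8 to the racemate, that is 18 together with its enantiomer F8. This is resolved by fractional crystallisation of the 1-phenylethylammonium salt of 18 F9 (with one enantiomer of the amine, whichever gives the less soluble salt of the wanted acid); acidification returns 18.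

Step 15. The carbene may insert into a C–H bond of the neighbouring 6-methoxy group, or azine formation may outrun the cyclopropanation. The fallback sets out from 32 and returns at 35. The diazo compound 34 is generated from salt 33 without rhodium (NaH, then 60 °C in dioxane) and left to add as a 1,3-dipole to the tethered enol ether to give the fused 1-pyrazoline F10. Irradiation (350 nm, benzene) should then expel nitrogen and give 35.

Further compounds
F1 | step 19 | 4-[(tert-butyldimethylsilyl)oxy]-2-hydroxy-3,6-dimethoxybenzaldehyde | COc1cc(O[Si](C)(C)C(C)(C)C)c(OC)c(O)c1C=O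
F2 | step 19 | 5-[(tert-butyldimethylsilyl)oxy]-2-(1-hydroxy-3-methylbut-2-en-1-yl)-3,6-dimethoxyphenol (racemic) | COc1cc(O[Si](C)(C)C(C)(C)C)c(OC)c(O)c1C(O)C=C(C)C
F3 | step 19 | tert-butyl[(5,8-dimethoxy-2,2-dimethyl-2H-chromen-7-yl)oxy]dimethylsilane | COc1cc(O[Si](C)(C)C(C)(C)C)c(OC)c2OC(C)(C)C=Cc12
F4 | step 19 | 5,8-dimethoxy-2,2-dimethyl-2H-chromen-7-ol | COc1cc(O)c(OC)c2OC(C)(C)C=Cc12
F5 | step 19 | 5,8-dimethoxy-2,2-dimethyl-6-(3-methylbut-2-en-1-yl)-2H-chromen-7-ol | COc1c(CC=C(C)C)c(O)c(OC)c2OC(C)(C)C=Cc12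
F6 | step 19 | 5,8-dimethoxy-2,2-dimethyl-6-(3-methylbut-2-en-1-yl)-2H-chromen-7-yl ester of acid 18 | COc1c(CC=C(C)C)c(OC(=O)C4=C[C@]5(O)C[C@H]6C(C)(C)O[C@@](CC=C(C)C)(C5=O)[C@@]46O)c(OC)c2OC(C)(C)C=Cc12
F7 | step 7 | diastereomer of 15 with the mirror-image cage and the same (1R,2S,5R)-menthyl groups | COC(=O)C1=C[C@@]2(OCO[C@@H]4C[C@H](C)CC[C@H]4C(C)C)C[C@@H]3C(C)(C)O[C@](CC=C(C)C)(C2=O)[C@]13OCO[C@@H]1C[C@H](C)CC[C@H]1C(C)C
F8 | step 7 | enantiomer of acid 18 | OC(=O)C1=C[C@@]2(O)C[C@@H]3C(C)(C)O[C@](CC=C(C)C)(C2=O)[C@]13O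
F9 | step 7 | 1-phenylethylammonium salt of acid 18 (hand of the amine not drawn) | CC([NH3+])c1ccccc1.[O-]C(=O)C1=C[C@]2(O)C[C@H]3C(C)(C)O[C@@](CC=C(C)C)(C2=O)[C@@]13O
F10 | step 15 | 1-pyrazoline from intramolecular cycloaddition of 34 (cis-fused, racemic) | COc1cc(O[Si](C)(C)C(C)(C)C)c(OC)c2OC3C(c12)N=NC3(C)C
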